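The route rests on breaking the C1'–C2' bond between the two quaternary carbons of the bromotrimethylcyclopentane, whose C1' sits on C7 next to the C8 carbonyl of ring B. In one operation a bromonium ion at C3' of a prenyl terminus closes the cyclopentane onto C1' of a Z-configured C7=C1' alkylidene while the axial hydrogen of a C8 silyloxy carbinol shifts to C7, so the ring, the C3' bromide, the C1' stereocentre and the C8 ketone all arise together. The precursor is a trans-decalin already carrying the C1 bromide and the protected 4,5-diol, with a 6-methylhept-5-en-2-ylidene group at C7; a nickel-catalysed ynal cyclisation fixes its geometry.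

Key step: step 13

Remark 1: locants follow the eudesmane pattern of the decalin (C1 CHBr, C4 C(OH)Me, C5 C–OH, C7 side-chain carbon, C8 carbonyl, C10 CMe) and C1'–C5' for the cyclopentane; the C7 configuration of ketone 21 is taken as the equatorial epimer and is erased in step 14.

Remark 2: the cascade can give (1'R) only if C2' reaches C1' of the Z alkene on the face opposite the C10 methyl while hydride leaves C8 from the methyl face; the precursor is therefore built as the 8R carbinol (oxygen equatorial and trans to the C10 methyl, C8–H axial), because in the 8-epimer that hydrogen is equatorial and lies on the face that C2' must use.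

Step 1
Reactants: 1 2-methylcyclohexane-1,3-dione; 2 allyl bromide
Product: 3 2-allyl-2-methylcyclohexane-1,3-dione
Conditions: aq. NaOH (1 M), Bu4NI (cat.), 23 °C
Reagents that add atoms: none
Why: C-allylation of the stabilised dione enolate (SN2 alkylation in aqueous base) installs the future C10 quaternary carbon as a prochiral centre.

Step 2
Reactants: 3 2-allyl-2-methylcyclohexane-1,3-dione
Product: 4 (2R,3R)-2-allyl-3-hydroxy-2-methylcyclohexan-1-one
Conditions: (S)-2-methyl-CBS-oxazaborolidine (0.2 equiv), catecholborane (1.1 equiv), toluene, −78 to −40 °C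
Reagents that add atoms: none
Why: Corey–Bakshi–Shibata reduction desymmetrises the prochiral dione, the catalyst reducing one enantiotopic carbonyl with the quaternary carbon as the large group (3R) and hydride entering syn to the smaller methyl group, so the hydroxyl should end cis to allyl and trans to methyl, which fixes C10 and C1; the minor diastereomer is removed by chromatography.

Step 3
Reactants: 4 (2R,3R)-2-allyl-3-hydroxy-2-methylcyclohexan-1-one
Product: 5 (2R,3R)-2-allyl-3-[(tert-butyldimethylsilyl)oxy]-2-methylcyclohexan-1-one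
Conditions: TBSCl, imidazole, DMF, 40 °C
Reagents that add atoms: tert-butyldimethylsilyl chloride, CC(C)(C)[Si](C)(C)Cl
Why: Silylation of the secondary alcohol blocks retro-aldol cleavage under base and places a bulky group on the allyl face for the stereocontrol of step 5.

Step 4
Reactants: 5 (2R,3R)-2-allyl-3-[(tert-butyldimethylsilyl)oxy]-2-methylcyclohexan-1-one
Product: 6 (5R,6R)-6-allyl-5-[(tert-butyldimethylsilyl)oxy]-2-hydroxy-6-methylcyclohex-2-en-1-one
Conditions: O2 (1 atm), KOt-Bu (3 equiv), t-BuOH–THF, 0 to 23 °C; then AcOH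
Reagents that add atoms: dioxygen, O=O
Why: Base-mediated autoxidation of the only enolisable α-methylene (C4) gives the α-hydroperoxide, which collapses (Kornblum–DeLaMare type) to the 1,2-dione resting as its enol (diosphenol); C10 has no hydrogen, so the regiochemistry is forced and no stereocentre is touched.

Step 5
Reactants: 6 (5R,6R)-6-allyl-5-[(tert-butyldimethylsilyl)oxy]-2-hydroxy-6-methylcyclohex-2-en-1-one; 7 1-bromobut-2-yne
Product: 9 (2R,3R,4R)-3-allyl-2-(but-2-yn-1-yl)-4-[(tert-butyldimethylsilyl)oxy]-2-hydroxy-3-methylcyclohexan-1-one, via buta-2,3-dien-2-ylzinc bromide 8 (not isolated)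
Conditions: Zn dust (activated, 4 equiv), 7 (3 equiv), THF, 0 to 23 °C; aq. NH4Cl
Reagents that add atoms: none
Why: Barbier propargylation in which the allenylzinc bromide, after one equivalent has deprotonated the enol, adds at its CH2 terminus through a cyclic SE2' transition state to the only free carbonyl (C5) from the face of the C10 methyl, anti to the pseudoaxial allyl and the silyloxy group, so that C5 should form with the butynyl arm trans to the allyl arm; work-up returns the C4 ketone.

Step 6
Reactants: 9 (2R,3R,4R)-3-allyl-2-(but-2-yn-1-yl)-4-[(tert-butyldimethylsilyl)oxy]-2-hydroxy-3-methylcyclohexan-1-one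
Product: 10 (2R,3R,4R)-3-allyl-2-(but-2-yn-1-yl)-2,4-dihydroxy-3-methylcyclohexan-1-one
Conditions: Bu4NF, AcOH, THF, 0 to 23 °C
Reagents that add atoms: none
Why: Fluoride cleaves the secondary silyl ether, the acetic acid buffer keeping the α-ketol from base-induced rearrangement; no stereocentre changes.

Step 7
Reactants: 10 (2R,3R,4R)-3-allyl-2-(but-2-yn-1-yl)-2,4-dihydroxy-3-methylcyclohexan-1-one
Product: 11 (2R,3S,4S)-3-allyl-4-bromo-2-(but-2-yn-1-yl)-2-hydroxy-3-methylcyclohexan-1-one
Conditions: CBr4, PPh3, 2,6-lutidine, toluene, 60 °C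
Reagents that add atoms: carbon tetrabromide, BrC(Br)(Br)Br
Why: Appel reaction in which bromide displaces the oxyphosphonium ion at C1 by SN2 with inversion, giving the bromide cis to the C10 methyl; the tertiary α-keto carbinol is not activated, and substitution at a cyclohexyl carbon flanked by a quaternary centre, though slow, is an established use of this reaction.

Step 8
Reactants: 11 (2R,3S,4S)-3-allyl-4-bromo-2-(but-2-yn-1-yl)-2-hydroxy-3-methylcyclohexan-1-one
Product: 12 (1R,2R,3S,4S)-3-allyl-4-bromo-2-(but-2-yn-1-yl)-1,3-dimethylcyclohexane-1,2-diol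
Conditions: MeMgBr (3.5 equiv), Et2O–CH2Cl2, −78 to 0 °C; aq. NH4Cl
Reagents that add atoms: methylmagnesium bromide, C[Mg]Br
Why: Chelation-controlled (Cram-chelate) Grignard addition in which methyl adds to the C4 ketone syn to the C5 alkoxide and anti to the butynyl group, the other face being blocked by the axial C10 methyl in the chair that keeps the C1 bromide equatorial, so that C4 should form with its hydroxyl trans to the C5 hydroxyl.

Step 9
Reactants: 12 (1R,2R,3S,4S)-3-allyl-4-bromo-2-(but-2-yn-1-yl)-1,3-dimethylcyclohexane-1,2-diol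
Product: 13 [(1R,2R,3S,4S)-3-allyl-4-bromo-2-(but-2-yn-1-yl)-1,3-dimethylcyclohexane-1,2-diyl]bis(oxy)bis(trimethylsilane)
Conditions: Me3SiOTf (3 equiv), 2,6-lutidine, CH2Cl2, −78 to 0 °C
Reagents that add atoms: trimethylsilyl triflate, C[Si](C)(C)OS(=O)(=O)C(F)(F)F
Why: The silyl triflate silylates both hindered tertiary hydroxyls, so that the C5 oxygen cannot form a lactol with the aldehyde made in the next step.

Step 10
Reactants: 13 [(1R,2R,3S,4S)-3-allyl-4-bromo-2-(but-2-yn-1-yl)-1,3-dimethylcyclohexane-1,2-diyl]bis(oxy)bis(trimethylsilane)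
Product: 14 2-[(1S,2R,3R,6S)-6-bromo-2-(but-2-yn-1-yl)-1,3-dimethyl-2,3-bis(trimethylsilyloxy)cyclohexyl]acetaldehyde
Conditions: O3, CH2Cl2, pyridine, −78 °C (Sudan Red 7B end point); PPh3
Reagents that add atoms: ozone, [O-][O+]=O
Why: Ozonolysis, in which ozone cleaves the monosubstituted alkene much faster than the dialkyl alkyne and reductive work-up gives the aldehyde that becomes C8; no stereocentre is involved.

Step 11
Reactants: 14 2-[(1S,2R,3R,6S)-6-bromo-2-(but-2-yn-1-yl)-1,3-dimethyl-2,3-bis(trimethylsilyloxy)cyclohexyl]acetaldehyde; 15 5-bromo-2-methylpent-2-ene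
Product: 18 (2R,3Z,4aR,5R,8S,8aS)-8-bromo-5,8a-dimethyl-3-(6-methylhept-5-en-2-ylidene)-4a,5-bis[(trimethylsilyl)oxy]decahydronaphthalen-2-ol, via (4-methylpent-3-en-1-yl)magnesium bromide 16 (not isolated), via (4-methylpent-3-en-1-yl)zinc chloride 17 (not isolated)
Conditions: 15, Mg, THF; ZnCl2, 0 °C; then 14, Ni(cod)2 (10 mol %, no phosphine), THF, 0 °C; aq. NH4Cl
Reagents that add atoms: none
Why: Nickel-catalysed alkylative cyclisation of an ynal with an organozinc, in which zerovalent nickel couples aldehyde C8 and alkyne C7 to an oxanickelacyclopentene, transmetalation and reductive elimination place the alkyl group on C1' cis to C8 (Z alkene by syn addition), and chair-like closure with the oxygen in the metallacycle plane should give the equatorial C8 oxygen trans to the C10 methyl; phosphine-free conditions favour alkyl transfer over β-hydride elimination, and the hindered secondary bromide is not expected to add oxidatively.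

Step 12
Reactants: 18 (2R,3Z,4aR,5R,8S,8aS)-8-bromo-5,8a-dimethyl-3-(6-methylhept-5-en-2-ylidene)-4a,5-bis[(trimethylsilyl)oxy]decahydronaphthalen-2-ol
Product: 19 triethyl{[(2R,3Z,4aR,5R,8S,8aS)-8-bromo-5,8a-dimethyl-3-(6-methylhept-5-en-2-ylidene)-4a,5-bis(trimethylsilyloxy)decahydronaphthalen-2-yl]oxy}silane
Conditions: Et3SiOTf, 2,6-lutidine, CH2Cl2, −78 °C
Reagents that add atoms: triethylsilyl triflate, CC[Si](CC)(CC)OS(=O)(=O)C(F)(F)F
Why: Silylation of the allylic C8 hydroxyl leaves no free hydroxyl in the cascade substrate and lets the cascade end by loss of a silyl cation instead of a proton.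

Step 13
Reactants: 19 triethyl{[(2R,3Z,4aR,5R,8S,8aS)-8-bromo-5,8a-dimethyl-3-(6-methylhept-5-en-2-ylidene)-4a,5-bis(trimethylsilyloxy)decahydronaphthalen-2-yl]oxy}silane
Product: 21 (3S,4aR,5R,8S,8aS)-8-bromo-3-[(1R,3R)-3-bromo-1,2,2-trimethylcyclopentyl]-4a,5-dihydroxy-5,8a-dimethyloctahydronaphthalen-2(1H)-one, via 4,5-bis(trimethylsilyl) ether of the 7-epimeric ketone 20 (not isolated)
Conditions: Et2SBr·SbCl5Br (1.1 equiv), MeNO2, −25 °C, 10 min; aq. NaHCO3–Na2SO3; then 1 M HCl, THF, 23 °C
Reagents that add atoms: bromodiethylsulfonium bromopentachloroantimonate, CC[S+](Br)CC.Cl[Sb-](Cl)(Cl)(Cl)(Cl)Br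
Why: Proposed new method: Br+ is taken up by the accessible trisubstituted prenyl alkene (the tetrasubstituted C7=C1' alkene is shielded and inductively deactivated by the allylic silyloxy group), the bromonium ion opens to the tertiary C2' cation, and C1' of the C7=C1' alkene captures it while the axial C8–H migrates to C7, the silyloxocarbenium ion then losing Et3Si+ to halide to give the C8 ketone without release of acid. The closest known reaction types are bromonium-initiated cation–olefin cyclisation with this reagent, which closes six-membered rings, and the Prins–pinacol and halo-semipinacol 1,2-shifts of allylic silyl ethers; their merger in a five-membered closure is untested. The cyclopentane closes 5-exo-trig with respect to the C7=C1' alkene (C1' in the ring, C7 outside), which should be favoured over 6-endo attack at C7 because C7 is flanked by C6 and the silyloxy-bearing C8 and because only attack at C1' leaves a cation that the aligned C8–H can quench. C1' (R) is controlled by the Z geometry together with the axial C8–H on the face of the C10 methyl, since anti addition puts C2' on the opposite face of C1' and relieves the A(1,3) strain between the C8 oxygen and C5'; C3' (R) follows from anti opening of the bromonium ion in the envelope in which bromine lies over the C7 terminus, where it can bridge to the developing cation, which places Br cis to the decalin; C7 is set by the suprafacial hydride shift and should equilibrate to the equatorial epimer during the acidic work-up that also removes the trimethylsilyl groups. The step needs chemoselectivity for the prenyl alkene, five- over six-membered closure and C1'/C3' diastereocontrol, of which the C3' control is the least secured.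

Step 14
Reactants: 21 (3S,4aR,5R,8S,8aS)-8-bromo-3-[(1R,3R)-3-bromo-1,2,2-trimethylcyclopentyl]-4a,5-dihydroxy-5,8a-dimethyloctahydronaphthalen-2(1H)-one
Product: 22 (4aR,5R,8S,8aS)-8-bromo-3-[(1R,3R)-3-bromo-1,2,2-trimethylcyclopentyl]-4a,5-dihydroxy-5,8a-dimethyl-4a,5,6,7,8,8a-hexahydronaphthalen-2(1H)-one
Conditions: IBX (3 equiv), DMSO–fluorobenzene, 70 °C
Reagents that add atoms: none
Why: IBX dehydrogenation through the enol, in which only the C7 enol has a β-hydrogen (at C6) because C9 is flanked by the quaternary C10, so the C6=C7 enone should form whatever the C7 configuration; the tertiary hydroxyls and both secondary bromides are inert to IBX.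

Compound list
1 | 2-methylcyclohexane-1,3-dione | CC1C(=O)CCCC1=O | starting material
2 | allyl bromide | C=CCBr | starting material
3 | 2-allyl-2-methylcyclohexane-1,3-dione | C=CCC1(C)C(=O)CCCC1=O | intermediate
4 | (2R,3R)-2-allyl-3-hydroxy-2-methylcyclohexan-1-one | C=CC[C@@]1(C)C(=O)CCC[C@H]1O | intermediate
5 | (2R,3R)-2-allyl-3-[(tert-butyldimethylsilyl)oxy]-2-methylcyclohexan-1-one | C=CC[C@@]1(C)C(=O)CCC[C@H]1O[Si](C)(C)C(C)(C)C | intermediate
6 | (5R,6R)-6-allyl-5-[(tert-butyldimethylsilyl)oxy]-2-hydroxy-6-methylcyclohex-2-en-1-one | C=CC[C@@]1(C)C(=O)C(O)=CC[C@H]1O[Si](C)(C)C(C)(C)C | intermediate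
7 | 1-bromobut-2-yne | CC#CCBr | starting material
8 | buta-2,3-dien-2-ylzinc bromide | C=C=C(C)[Zn]Br | intermediate (not isolated)
9 | (2R,3R,4R)-3-allyl-2-(but-2-yn-1-yl)-4-[(tert-butyldimethylsilyl)oxy]-2-hydroxy-3-methylcyclohexan-1-one | C=CC[C@@]1(C)[C@](O)(CC#CC)C(=O)CC[C@H]1O[Si](C)(C)C(C)(C)C | intermediate
10 | (2R,3R,4R)-3-allyl-2-(but-2-yn-1-yl)-2,4-dihydroxy-3-methylcyclohexan-1-one | C=CC[C@@]1(C)[C@](O)(CC#CC)C(=O)CC[C@H]1O | intermediate
11 | (2R,3S,4S)-3-allyl-4-bromo-2-(but-2-yn-1-yl)-2-hydroxy-3-methylcyclohexan-1-one | C=CC[C@@]1(C)[C@](O)(CC#CC)C(=O)CC[C@@H]1Br | intermediate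
12 | (1R,2R,3S,4S)-3-allyl-4-bromo-2-(but-2-yn-1-yl)-1,3-dimethylcyclohexane-1,2-diol | C=CC[C@@]1(C)[C@](O)(CC#CC)[C@](C)(O)CC[C@@H]1Br | intermediate
13 | [(1R,2R,3S,4S)-3-allyl-4-bromo-2-(but-2-yn-1-yl)-1,3-dimethylcyclohexane-1,2-diyl]bis(oxy)bis(trimethylsilane) | C=CC[C@@]1(C)[C@](O[Si](C)(C)C)(CC#CC)[C@](C)(O[Si](C)(C)C)CC[C@@H]1Br | intermediate
14 | 2-[(1S,2R,3R,6S)-6-bromo-2-(but-2-yn-1-yl)-1,3-dimethyl-2,3-bis(trimethylsilyloxy)cyclohexyl]acetaldehyde | O=CC[C@@]1(C)[C@](O[Si](C)(C)C)(CC#CC)[C@](C)(O[Si](C)(C)C)CC[C@@H]1Br | intermediate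
15 | 5-bromo-2-methylpent-2-ene | CC(C)=CCCBr | starting material
16 | (4-methylpent-3-en-1-yl)magnesium bromide | CC(C)=CCC[Mg]Br | intermediate (not isolated)
17 | (4-methylpent-3-en-1-yl)zinc chloride | CC(C)=CCC[Zn]Cl | intermediate (not isolated)
18 | (2R,3Z,4aR,5R,8S,8aS)-8-bromo-5,8a-dimethyl-3-(6-methylhept-5-en-2-ylidene)-4a,5-bis[(trimethylsilyl)oxy]decahydronaphthalen-2-ol | CC(C)=CCC/C(C)=C1/C[C@]2(O[Si](C)(C)C)[C@](C)(O[Si](C)(C)C)CC[C@H](Br)[C@@]2(C)C[C@H]1O | intermediate
19 | triethyl{[(2R,3Z,4aR,5R,8S,8aS)-8-bromo-5,8a-dimethyl-3-(6-methylhept-5-en-2-ylidene)-4a,5-bis(trimethylsilyloxy)decahydronaphthalen-2-yl]oxy}silane (key-step precursor) | CC(C)=CCC/C(C)=C1/C[C@]2(O[Si](C)(C)C)[C@](C)(O[Si](C)(C)C)CC[C@H](Br)[C@@]2(C)C[C@H]1O[Si](CC)(CC)CC | intermediate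
20 | (3R,4aR,5R,8S,8aS)-8-bromo-3-[(1R,3R)-3-bromo-1,2,2-trimethylcyclopentyl]-5,8a-dimethyl-4a,5-bis[(trimethylsilyl)oxy]octahydronaphthalen-2(1H)-one | CC1(C)[C@H](Br)CC[C@]1(C)[C@H]1C[C@]2(O[Si](C)(C)C)[C@](C)(O[Si](C)(C)C)CC[C@H](Br)[C@@]2(C)CC1=O | intermediate (not isolated)
21 | (3S,4aR,5R,8S,8aS)-8-bromo-3-[(1R,3R)-3-bromo-1,2,2-trimethylcyclopentyl]-4a,5-dihydroxy-5,8a-dimethyloctahydronaphthalen-2(1H)-one (key-step product) | CC1(C)[C@H](Br)CC[C@]1(C)[C@@H]1C[C@]2(O)[C@](C)(O)CC[C@H](Br)[C@@]2(C)CC1=O | intermediate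
22 | (4aR,5R,8S,8aS)-8-bromo-3-[(1R,3R)-3-bromo-1,2,2-trimethylcyclopentyl]-4a,5-dihydroxy-5,8a-dimethyl-4a,5,6,7,8,8a-hexahydronaphthalen-2(1H)-one | CC1(C)[C@H](Br)CC[C@]1(C)C1=C[C@]2(O)[C@](C)(O)CC[C@H](Br)[C@@]2(C)CC1=O | target

Total step count: 14. Longest linear sequence: 14 steps (1 to 22).

Steps most likely to fail

Step 13. Bromine may be transferred to the tetrasubstituted C7=C1' alkene and trigger a bromo-semipinacol shift, C2' may close on C7 to give a six-membered spiro ring, or closure may run through the other bromonium diastereomer and give the C3' epimer. The fallback uses known chemistry and sets out from 18. Dess–Martin periodinane should oxidise 18 to the Z enone F1. Shi epoxidation of the prenyl alkene (fructose-derived ketone of the enantiomeric series that gives the 3'S epoxide, KHSO5, buffered MeCN–dimethoxymethane–water, 0 °C) should give the epoxy enone F2, the electron-poor enone alkene being left alone. Cp2TiCl (trivalent titanium, made from Cp2TiCl2 and Zn in THF) should open the epoxide to the tertiary C2' radical, which closes 5-exo onto C1' of the enone through a chair-like transition state with the titanoxy group pseudo-equatorial, so that oxygen ends trans to the decalin in the 3'-hydroxycyclopentyl ketone F3. An Appel reaction (CBr4, PPh3) with inversion at C3' should give the dibromo ketone bis(trimethylsilyl) ether F4, and 1 M HCl in THF removes the silyl groups and comes back to the route at 21.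

Step 11. β-Hydride elimination from the alkylnickel intermediate may outrun reductive elimination, so that hydrogen and not the 4-methylpent-3-enyl group is delivered to C1'. The fallback sets out from 14 and transfers an sp2 group that cannot undergo this elimination. The same nickel-catalysed cyclisation with vinylzinc chloride (from vinylmagnesium bromide and ZnCl2) should give the Z dienol F5, and Et3SiOTf with 2,6-lutidine gives the dienyl triethylsilyl ether F6. 9-BBN should hydroborate only the terminal vinyl group to give the B-alkyl-9-BBN adduct F7 (not isolated). B-alkyl Suzuki–Miyaura coupling with 1-bromo-2-methylprop-1-ene (Pd(dppf)Cl2, K3PO4, THF–water) then builds the prenyl terminus and comes back to the route at 19.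

Step 7. Elimination, or a 1,2-shift of a substituent of the neighbouring quaternary carbon, may outrun substitution of the oxyphosphonium ion at the neopentylic C1. The fallback sets out from 10 and replaces in situ phosphorus activation by an isolated sulfonate and a separate displacement. Chloromethanesulfonyl chloride and pyridine in CH2Cl2 at 0 °C should esterify only the secondary hydroxyl to give the chloromethanesulfonate F8. Bu4NBr in toluene at 60 °C then displaces it with inversion and comes back to the route at 11.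

Further compounds
F1 | step 13 | (3Z,4aR,5R,8S,8aS)-8-bromo-5,8a-dimethyl-3-(6-methylhept-5-en-2-ylidene)-4a,5-bis[(trimethylsilyl)oxy]octahydronaphthalen-2(1H)-one | CC(C)=CCC/C(C)=C1/C[C@]2(O[Si](C)(C)C)[C@](C)(O[Si](C)(C)C)CC[C@H](Br)[C@@]2(C)CC1=O
F2 | step 13 | (3Z,4aR,5R,8S,8aS)-8-bromo-3-{4-[(2S)-3,3-dimethyloxiran-2-yl]butan-2-ylidene}-5,8a-dimethyl-4a,5-bis[(trimethylsilyl)oxy]octahydronaphthalen-2(1H)-one | CC1(C)O[C@H]1CC/C(C)=C1/C[C@]2(O[Si](C)(C)C)[C@](C)(O[Si](C)(C)C)CC[C@H](Br)[C@@]2(C)CC1=O
F3 | step 13 | (3S,4aR,5R,8S,8aS)-8-bromo-3-[(1R,3S)-3-hydroxy-1,2,2-trimethylcyclopentyl]-5,8a-dimethyl-4a,5-bis[(trimethylsilyl)oxy]octahydronaphthalen-2(1H)-one | CC1(C)[C@@H](O)CC[C@]1(C)[C@@H]1C[C@]2(O[Si](C)(C)C)[C@](C)(O[Si](C)(C)C)CC[C@H](Br)[C@@]2(C)CC1=O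
F4 | step 13 | (3S,4aR,5R,8S,8aS)-8-bromo-3-[(1R,3R)-3-bromo-1,2,2-trimethylcyclopentyl]-5,8a-dimethyl-4a,5-bis[(trimethylsilyl)oxy]octahydronaphthalen-2(1H)-one | CC1(C)[C@H](Br)CC[C@]1(C)[C@@H]1C[C@]2(O[Si](C)(C)C)[C@](C)(O[Si](C)(C)C)CC[C@H](Br)[C@@]2(C)CC1=O
F5 | step 11 | (2R,3Z,4aR,5R,8S,8aS)-8-bromo-3-(but-3-en-2-ylidene)-5,8a-dimethyl-4a,5-bis[(trimethylsilyl)oxy]decahydronaphthalen-2-ol | C=C/C(C)=C1/C[C@]2(O[Si](C)(C)C)[C@](C)(O[Si](C)(C)C)CC[C@H](Br)[C@@]2(C)C[C@H]1O
F6 | step 11 | triethylsilyl ether of F5 at the C8 oxygen | C=C/C(C)=C1/C[C@]2(O[Si](C)(C)C)[C@](C)(O[Si](C)(C)C)CC[C@H](Br)[C@@]2(C)C[C@H]1O[Si](CC)(CC)CC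
F7 | step 11 | 9-BBN adduct of F6 with boron on the terminal carbon of the former vinyl group | C1CCC2CCCC1B2CC/C(C)=C1/C[C@]2(O[Si](C)(C)C)[C@](C)(O[Si](C)(C)C)CC[C@H](Br)[C@@]2(C)C[C@H]1O[Si](CC)(CC)CC
F8 | step 7 | (1R,2R,3R)-2-allyl-3-(but-2-yn-1-yl)-3-hydroxy-2-methyl-4-oxocyclohexyl chloromethanesulfonate | C=CC[C@@]1(C)[C@](O)(CC#CC)C(=O)CC[C@H]1OS(=O)(=O)CCl
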